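Ring numbering used below: C1(CH3)=C2–C3–C4=C5(CH3)–C6–C7–C8(OH)–C9–C10–C11(CH3)=C12–C13–C14(–C1); side chain on C8: C1′(CH3)–C2′–C3′–C4′=C5′(CH3)–C6′H2OH; arm a = C7 to C14, arm b = C9 to C13.
Enabling feature: C13 and C14 are the two adjacent allylic CH2 groups of the 14-membered ring (C13 next to the E C11=C12 alkene, C14 next to the Z C1=C2 alkene), so C13–C14 is an allyl–allyl junction. Both carbons are electrophilic at the allylic-halide level; a phenylsulfonyl group on C13 reverses its polarity for the ring closure and is removed afterwards.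
Retrosynthetic cuts, in order: C13–C14 (ring); C1=C2 (Z-olefination); C3–C4 and C5–CH3 (alkyne carboalumination, ethylene oxide); C1′–C2′ (epoxide opening, the carbinol CH2OH becoming the C1′ methyl); C7–C8 (alkyl–enol triflate coupling); C8–C1′ (diazoester homologation of a geraniol-derived aldehyde).
Forward order: geraniol → arm b β-keto ester → (E)-enol triflate → trisubstituted allylic alcohol → epoxy alcohol → side chain and C1′ → arm a grown from the alkyne (C4=C5, then C1=C2) → sulfone at C13, bromide at C14 → 14-membered ring → desulfonylation, desilylation.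
Stereochemistry: C8 and C1′ come from a Sharpless epoxidation (D-(−)-tartrate) of the geometrically defined allylic alcohol and SN2 opening at C1′. The E alkenes come from geraniol (C11=C12), syn-carboalumination (C4=C5) and SeO2 oxidation (C4′=C5′); the Z alkene (C1=C2) comes from a Still–Gennari olefination.

Key step: step 21

Remark: the CIP descriptor of the carbinol carbon changes along the route as the arm termini change priority; the spatial arrangement set in steps 8 and 11 is never touched.

Step 1
Reactants: 1 geraniol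
Product: 2 geranyl tert-butyldimethylsilyl ether
Conditions: tBuMe2SiCl, imidazole, CH2Cl2, 0 °C to rt
Reagents that add atoms: tert-butyldimethylsilyl chloride, C[Si](C)(Cl)C(C)(C)C
Why: Imidazole-mediated silylation of the primary allylic alcohol; no stereocentre is formed and the E alkene of geraniol is carried through unchanged.

Step 2
Reactants: 2 geranyl tert-butyldimethylsilyl ether
Product: 3 6,7-epoxide of 2 (racemic)
Conditions: mCPBA, NaHCO3, CH2Cl2, −20 °C
Reagents that add atoms: 3-chloroperbenzoic acid, OOC(=O)c1cccc(Cl)c1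
Why: Prilezhaev epoxidation should take the remote, more electron-rich trisubstituted alkene in preference to the alkene deactivated by the allylic silyloxy group; the new stereocentre is racemic and is destroyed in step 3.

Step 3
Reactants: 3 6,7-epoxide of 2
Product: 4 (4E)-6-silyloxy-4-methylhex-4-enal
Conditions: H5IO6, THF/H2O, 0 °C
Reagents that add atoms: none
Why: Periodic acid hydrolyses the epoxide and cleaves the resulting glycol (Malaprade cleavage) to the aldehyde and acetone without touching the remaining alkene.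

Step 4
Reactants: 4 (4E)-6-silyloxy-4-methylhex-4-enal; 5 ethyl diazoacetate
Product: 6 arm b β-keto ester
Conditions: SnCl2 (10 mol %), CH2Cl2, rt
Reagents that add atoms: none
Why: Roskamp homologation: Lewis-acid-catalysed addition of the diazoester to the aldehyde followed by 1,2-hydride shift and loss of nitrogen gives the β-keto ester in one operation.

Step 5
Reactants: 6 arm b β-keto ester
Product: 7 (E)-enol triflate of 6
Conditions: Tf2O, aq. Me4NOH, hexane, 5 °C
Reagents that add atoms: trifluoromethanesulfonic anhydride, O=S(=O)(OS(=O)(=O)C(F)(F)F)C(F)(F)F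
Why: O-Triflation under aqueous tetraalkylammonium hydroxide (Schotten–Baumann-type) conditions goes through the non-chelated enolate, whose oxygen lies anti to the ester carbonyl, so the (E)-enol triflate (triflate trans to the ester, arm b cis) should form; this geometry later fixes the configuration at C8.

Step 6
Reactants: 7 (E)-enol triflate of 6; 8 (4-bromobut-1-yn-1-yl)trimethylsilane
Product: 10 (2E,6E)-enoate carrying both arms, via alkylzinc bromide 9 (not isolated)
Conditions: 8, Zn, LiCl, THF, 50 °C; then 7, PdCl2(dppf) (5 mol %), THF, rt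
Reagents that add atoms: zinc, [Zn] (retained only in 9)
Why: Negishi coupling: oxidative addition of the enol triflate to zerovalent palladium, transmetalation from the primary alkylzinc bromide and reductive elimination occur with retention of alkene geometry, so arm a takes the place of the triflate, trans to the ester.

Step 7
Reactants: 10 (2E,6E)-enoate carrying both arms
Product: 11 trisubstituted allylic alcohol
Conditions: iBu2AlH, CH2Cl2, −78 °C
Reagents that add atoms: none
Why: 1,2-Reduction of the enoate by the aluminium hydride at low temperature gives the allylic alcohol without isomerising the trisubstituted alkene; silyl ethers and the silylated alkyne are inert.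

Step 8
Reactants: 11 trisubstituted allylic alcohol
Product: 12 (2R,3R)-epoxy alcohol
Conditions: Ti(OiPr)4 (10 mol %), D-(−)-diethyl tartrate (12 mol %), tBuOOH, 4 Å molecular sieves, CH2Cl2, −20 °C
Reagents that add atoms: tert-butyl hydroperoxide, CC(C)(C)OO
Why: Sharpless asymmetric epoxidation: only the alkene of the allylic alcohol is activated by the titanium–tartrate complex, and with D-(−)-tartrate oxygen should be delivered to the face that gives the (2R,3R)-epoxy alcohol, which fixes C8 (the fully substituted epoxide carbon) because the alkene geometry is defined.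

Step 9
Reactants: 13 5-bromo-2-methylpent-2-ene
Product: 14 (2E)-5-bromo-2-methylpent-2-en-1-ol
Conditions: SeO2 (cat.), tBuOOH, CH2Cl2, rt
Reagents that add atoms: tert-butyl hydroperoxide, CC(C)(C)OO
Why: SeO2-catalysed allylic oxidation (ene reaction then 2,3-sigmatropic shift) hydroxylates the (E)-methyl group of a trisubstituted alkene selectively, giving the (E)-allylic alcohol.

Step 10
Reactants: 14 (2E)-5-bromo-2-methylpent-2-en-1-ol
Product: 15 side-chain bromide (tert-butyldiphenylsilyl ether)
Conditions: tBuPh2SiCl, imidazole, CH2Cl2, rt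
Reagents that add atoms: tert-butyl(chloro)diphenylsilane, CC(C)(C)[Si](Cl)(c1ccccc1)c1ccccc1
Why: Imidazole-mediated silylation of the primary alcohol; the robust silyl ether is kept until the last step.

Step 11
Reactants: 12 (2R,3R)-epoxy alcohol; 15 side-chain bromide
Product: 17 (2S,3R)-1,3-diol with the side chain attached, via Grignard reagent 16 (not isolated)
Conditions: 15, Mg, THF; 12, nBuLi (1 equiv), THF, −78 °C; then 16, CuI (20 mol %), −40 to 0 °C
Reagents that add atoms: magnesium, [Mg] (retained only in 16)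
Why: Copper-catalysed Grignard opening of a 2,3-epoxy alcohol: C3 is fully substituted, so SN2 attack occurs at C2 with inversion, which forms the C1′–C2′ bond, releases the tertiary C8 hydroxyl and sets C1′ relative to C8.

Step 12
Reactants: 17 (2S,3R)-1,3-diol
Product: 18 primary tosylate of 17
Conditions: TsCl, pyridine, CH2Cl2, 0 °C
Reagents that add atoms: 4-toluenesulfonyl chloride, Cc1ccc(cc1)S(Cl)(=O)=O
Why: Selective sulfonylation of the primary hydroxyl; the tertiary hydroxyl is too hindered to react.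

Step 13
Reactants: 18 primary tosylate of 17
Product: 20 terminal alkyne with the C1′ methyl group, via C-silylated alkyne 19 (not isolated)
Conditions: LiBHEt3, THF, 0 °C to rt; then MeOH, K2CO3, rt
Reagents that add atoms: none
Why: Hydride displacement of the primary tosylate (SN2 with LiBHEt3) converts CH2OTs into the C1′ methyl group without touching either stereocentre, and base-catalysed methanolysis of the alkynyl C–Si bond in the same pot frees the terminal alkyne.

Step 14
Reactants: 20 terminal alkyne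
Product: 22 (E)-homoallylic alcohol (C2–OH), via alkenylalane 21 (not isolated)
Conditions: Me3Al, (C5H5)2ZrCl2 (cat.), CH2Cl2, 0 °C to rt; then nBuLi, THF, −78 °C; ethylene oxide, −78 °C to rt
Reagents that add atoms: trimethylaluminium, C[Al](C)C; ethylene oxide, C1CO1
Why: Zirconium-catalysed carboalumination (Negishi) adds methyl and aluminium syn across the terminal alkyne with methyl on the internal carbon, and the derived lithium alkenylalanate opens ethylene oxide with retention at the alkenyl carbon, so the (E)-C4=C5 alkene and the C3–C2 unit should result.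

Step 15
Reactants: 22 (E)-homoallylic alcohol
Product: 23 β,γ-unsaturated aldehyde (C2)
Conditions: Dess–Martin periodinane, NaHCO3, CH2Cl2, 0 °C
Reagents that add atoms: none
Why: Buffered Dess–Martin oxidation of the primary alcohol gives the β,γ-unsaturated aldehyde without moving the alkene into conjugation; the tertiary alcohol cannot be oxidised, and the aldehyde is used at once.

Step 16
Reactants: 23 β,γ-unsaturated aldehyde; 24 ethyl 2-[bis(2,2,2-trifluoroethoxy)phosphoryl]propanoate
Product: 25 (2Z)-enoate (C14 ester)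
Conditions: 24, KN(SiMe3)2, 18-crown-6, THF, −78 °C
Reagents that add atoms: none
Why: Still–Gennari olefination: the electron-poor phosphonate with a dissociated potassium counter-ion eliminates rapidly from the kinetic adduct, so the (Z)-α-methyl enoate (C14 cis to C3) should form, and the low temperature protects the skipped diene.

Step 17
Reactants: 25 (2Z)-enoate
Product: 26 C13 allylic alcohol
Conditions: pyridinium 4-toluenesulfonate (cat.), MeOH, rt
Reagents that add atoms: none
Why: Mild acid-catalysed methanolysis removes the primary tert-butyldimethylsilyl ether while the bulkier tert-butyldiphenylsilyl ether, the ester and the tertiary alcohol stay intact.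

Step 18
Reactants: 26 C13 allylic alcohol
Product: 28 C13 allylic phenyl sulfone, via allylic bromide 27 (not isolated)
Conditions: CBr4, PPh3, CH2Cl2, −20 °C; then PhSO2Na, DMF, rt
Reagents that add atoms: carbon tetrabromide, BrC(Br)(Br)Br (bromine retained only in 27); sodium benzenesulfinate, [Na+].[O-]S(=O)c1ccccc1
Why: Appel bromination of the primary allylic alcohol followed by SN2 displacement by sulfinate sulfur gives the primary allylic sulfone with the E alkene retained; the sulfonyl group is the helper that reverses the polarity of C13.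

Step 19
Reactants: 28 C13 allylic phenyl sulfone
Product: 29 (2Z)-allylic alcohol (C14–OH)
Conditions: iBu2AlH, CH2Cl2, −78 °C
Reagents that add atoms: none
Why: 1,2-Reduction of the ester by the aluminium hydride gives the (Z)-allylic alcohol; the sulfone is inert at this temperature.

Step 20
Reactants: 29 (2Z)-allylic alcohol
Product: 30 bromo sulfone (C14–Br, C13–SO2Ph)
Conditions: CBr4, PPh3, CH2Cl2, −20 °C
Reagents that add atoms: carbon tetrabromide, BrC(Br)(Br)Br
Why: Appel bromination converts the primary allylic alcohol into the bromide by direct SN2 substitution, so the Z geometry of C1=C2 is kept; the tertiary alcohol does not react under these conditions.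

Step 21
Reactants: 30 bromo sulfone
Product: 31 14-membered cyclic sulfone (both C13 epimers)
Conditions: KN(SiMe3)2 (2.2 equiv), THF (0.002 M), −78 to −20 °C
Reagents that add atoms: none
Why: Deprotonation gives the dianion (tertiary alkoxide and α-sulfonyl allyl carbanion at C13), and the carbanion displaces bromide at C14 in an intramolecular SN2 alkylation. The closest known reaction type is the high-dilution macrocyclisation of sulfone-stabilised allylic carbanions onto allylic halides used for fourteen-membered terpenoid rings; it joins two carbons that are both electrophilic at the allylic-halide level, which the sulfonyl group makes possible by reversing the polarity of C13. The fourteen-membered ring is closed in the 14-exo-tet mode. The only new stereocentre is C13; it is not controlled and need not be, because the sulfonyl group is removed in step 22 and both epimers then give the same compound. The step needs cyclisation to beat intermolecular alkylation (secured by the 0.002 M concentration), C- over O-alkylation (the soft carbanion is far more nucleophilic than the hindered tertiary alkoxide) and direct α-attack with retention of both neighbouring alkene geometries (a primary allylic bromide reacts by SN2 without touching C1=C2, and the sulfonyl allyl anion keeps the E geometry of C11=C12 at low temperature).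

Step 22
Reactants: 31 14-membered cyclic sulfone
Product: 32 macrocyclic triene (side-chain silyl ether)
Conditions: PdCl2(dppp) (10 mol %), LiBHEt3, THF, 0 °C to rt
Reagents that add atoms: none
Why: Palladium-catalysed reductive desulfonylation: zerovalent palladium formed in situ ionises the allylic C13–S bond and hydride is delivered to the less substituted terminus (C13) of the π-allyl complex, so C11=C12 stays in place with its E geometry and both C13 epimers converge on one product.

Step 23
Reactants: 32 macrocyclic triene (side-chain silyl ether)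
Product: 33 target
Conditions: Bu4NF, THF, rt
Reagents that add atoms: none
Why: Fluoride-mediated desilylation frees the primary allylic alcohol of the side chain and leaves the alkenes and the tertiary alcohol untouched.

Compound list
1 | geraniol, (2E)-3,7-dimethylocta-2,6-dien-1-ol | CC(C)=CCC/C(C)=C/CO | starting material
2 | tert-butyl{[(2E)-3,7-dimethylocta-2,6-dien-1-yl]oxy}dimethylsilane | CC(C)=CCC/C(C)=C/CO[Si](C)(C)C(C)(C)C | intermediate
3 | tert-butyl{[(2E)-5-(3,3-dimethyloxiran-2-yl)-3-methylpent-2-en-1-yl]oxy}dimethylsilane, racemic at the oxirane CH | CC1(C)OC1CC/C(C)=C/CO[Si](C)(C)C(C)(C)C | intermediate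
4 | (4E)-6-[(tert-butyldimethylsilyl)oxy]-4-methylhex-4-enal | O=CCC/C(C)=C/CO[Si](C)(C)C(C)(C)C | intermediate
5 | ethyl diazoacetate | CCOC(=O)C=[N+]=[N-] | starting material
6 | ethyl (6E)-8-[(tert-butyldimethylsilyl)oxy]-6-methyl-3-oxooct-6-enoate | CCOC(=O)CC(=O)CC/C(C)=C/CO[Si](C)(C)C(C)(C)C | intermediate
7 | ethyl (2E,6E)-8-[(tert-butyldimethylsilyl)oxy]-6-methyl-3-{[(trifluoromethyl)sulfonyl]oxy}octa-2,6-dienoate | CCOC(=O)/C=C(\CC/C(C)=C/CO[Si](C)(C)C(C)(C)C)OS(=O)(=O)C(F)(F)F | intermediate
8 | (4-bromobut-1-yn-1-yl)trimethylsilane | C[Si](C)(C)C#CCCBr | starting material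
9 | [4-(trimethylsilyl)but-3-yn-1-yl]zinc bromide | C[Si](C)(C)C#CCC[Zn]Br | intermediate
10 | ethyl (2E,6E)-8-[(tert-butyldimethylsilyl)oxy]-6-methyl-3-[4-(trimethylsilyl)but-3-yn-1-yl]octa-2,6-dienoate | CCOC(=O)/C=C(\CC/C(C)=C/CO[Si](C)(C)C(C)(C)C)CCC#C[Si](C)(C)C | intermediate
11 | (2E,6E)-8-[(tert-butyldimethylsilyl)oxy]-6-methyl-3-[4-(trimethylsilyl)but-3-yn-1-yl]octa-2,6-dien-1-ol | OC/C=C(\CC/C(C)=C/CO[Si](C)(C)C(C)(C)C)CCC#C[Si](C)(C)C | intermediate
12 | [(2R,3R)-3-{(3E)-5-[(tert-butyldimethylsilyl)oxy]-3-methylpent-3-en-1-yl}-3-[4-(trimethylsilyl)but-3-yn-1-yl]oxiran-2-yl]methanol | OC[C@H]1O[C@@]1(CCC#C[Si](C)(C)C)CC/C(C)=C/CO[Si](C)(C)C(C)(C)C | intermediate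
13 | 5-bromo-2-methylpent-2-ene | CC(C)=CCCBr | starting material
14 | (2E)-5-bromo-2-methylpent-2-en-1-ol | OC/C(C)=C/CCBr | intermediate
15 | {[(2E)-5-bromo-2-methylpent-2-en-1-yl]oxy}(tert-butyl)diphenylsilane | BrCC/C=C(\C)CO[Si](c1ccccc1)(c1ccccc1)C(C)(C)C | intermediate
16 | {(3E)-5-[(tert-butyldiphenylsilyl)oxy]-4-methylpent-3-en-1-yl}magnesium bromide | Br[Mg]CC/C=C(\C)CO[Si](c1ccccc1)(c1ccccc1)C(C)(C)C | intermediate
17 | (2S,3R)-2-{(3E)-5-[(tert-butyldiphenylsilyl)oxy]-4-methylpent-3-en-1-yl}-3-{(3E)-5-[(tert-butyldimethylsilyl)oxy]-3-methylpent-3-en-1-yl}-7-(trimethylsilyl)hept-6-yne-1,3-diol | OC[C@H](CC/C=C(\C)CO[Si](c1ccccc1)(c1ccccc1)C(C)(C)C)[C@](O)(CCC#C[Si](C)(C)C)CC/C(C)=C/CO[Si](C)(C)C(C)(C)C | intermediate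
18 | primary 4-toluenesulfonate of 17, (2S,3R) | Cc1ccc(cc1)S(=O)(=O)OC[C@H](CC/C=C(\C)CO[Si](c1ccccc1)(c1ccccc1)C(C)(C)C)[C@](O)(CCC#C[Si](C)(C)C)CC/C(C)=C/CO[Si](C)(C)C(C)(C)C | intermediate
19 | (2E,6R,7R,10E)-1-[(tert-butyldiphenylsilyl)oxy]-12-[(tert-butyldimethylsilyl)oxy]-2,6,10-trimethyl-7-[4-(trimethylsilyl)but-3-yn-1-yl]dodeca-2,10-dien-7-ol | C[C@H](CC/C=C(\C)CO[Si](c1ccccc1)(c1ccccc1)C(C)(C)C)[C@](O)(CCC#C[Si](C)(C)C)CC/C(C)=C/CO[Si](C)(C)C(C)(C)C | intermediate
20 | (2E,6R,7S,10E)-7-(but-3-yn-1-yl)-1-[(tert-butyldiphenylsilyl)oxy]-12-[(tert-butyldimethylsilyl)oxy]-2,6,10-trimethyldodeca-2,10-dien-7-ol | C[C@H](CC/C=C(\C)CO[Si](c1ccccc1)(c1ccccc1)C(C)(C)C)[C@](O)(CCC#C)CC/C(C)=C/CO[Si](C)(C)C(C)(C)C | intermediate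
21 | (E)-alkenyl(dimethyl)alane from 20 (aluminium on C4, methyl on C5), C8 oxygen as its dimethylaluminium alkoxide | C[C@H](CC/C=C(\C)CO[Si](c1ccccc1)(c1ccccc1)C(C)(C)C)[C@](O[Al](C)C)(CC/C(C)=C/[Al](C)C)CC/C(C)=C/CO[Si](C)(C)C(C)(C)C | intermediate
22 | (3E,7S,8R,11E)-13-[(tert-butyldiphenylsilyl)oxy]-7-{(3E)-5-[(tert-butyldimethylsilyl)oxy]-3-methylpent-3-en-1-yl}-4,8,12-trimethyltrideca-3,11-diene-1,7-diol | C[C@H](CC/C=C(\C)CO[Si](c1ccccc1)(c1ccccc1)C(C)(C)C)[C@](O)(CC/C(C)=C/CCO)CC/C(C)=C/CO[Si](C)(C)C(C)(C)C | intermediate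
23 | (3E,7S,8R,11E)-13-[(tert-butyldiphenylsilyl)oxy]-7-{(3E)-5-[(tert-butyldimethylsilyl)oxy]-3-methylpent-3-en-1-yl}-7-hydroxy-4,8,12-trimethyltrideca-3,11-dienal | C[C@H](CC/C=C(\C)CO[Si](c1ccccc1)(c1ccccc1)C(C)(C)C)[C@](O)(CC/C(C)=C/CC=O)CC/C(C)=C/CO[Si](C)(C)C(C)(C)C | intermediate
24 | ethyl 2-[bis(2,2,2-trifluoroethoxy)phosphoryl]propanoate | CCOC(=O)C(C)P(=O)(OCC(F)(F)F)OCC(F)(F)F | starting material
25 | ethyl (2Z,5E,9S,10R,13E)-15-[(tert-butyldiphenylsilyl)oxy]-9-{(3E)-5-[(tert-butyldimethylsilyl)oxy]-3-methylpent-3-en-1-yl}-9-hydroxy-2,6,10,14-tetramethylpentadeca-2,5,13-trienoate | C[C@H](CC/C=C(\C)CO[Si](c1ccccc1)(c1ccccc1)C(C)(C)C)[C@](O)(CC/C(C)=C/C/C=C(/C)C(=O)OCC)CC/C(C)=C/CO[Si](C)(C)C(C)(C)C | intermediate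
26 | ethyl (2Z,5E,9S,10R,13E)-15-[(tert-butyldiphenylsilyl)oxy]-9-hydroxy-9-[(3E)-5-hydroxy-3-methylpent-3-en-1-yl]-2,6,10,14-tetramethylpentadeca-2,5,13-trienoate | C[C@H](CC/C=C(\C)CO[Si](c1ccccc1)(c1ccccc1)C(C)(C)C)[C@](O)(CC/C(C)=C/C/C=C(/C)C(=O)OCC)CC/C(C)=C/CO | intermediate
27 | ethyl (2Z,5E,9S,10R,13E)-9-[(3E)-5-bromo-3-methylpent-3-en-1-yl]-15-[(tert-butyldiphenylsilyl)oxy]-9-hydroxy-2,6,10,14-tetramethylpentadeca-2,5,13-trienoate | C[C@H](CC/C=C(\C)CO[Si](c1ccccc1)(c1ccccc1)C(C)(C)C)[C@](O)(CC/C(C)=C/C/C=C(/C)C(=O)OCC)CC/C(C)=C/CBr | intermediate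
28 | ethyl (2Z,5E,9S,10R,13E)-15-[(tert-butyldiphenylsilyl)oxy]-9-hydroxy-2,6,10,14-tetramethyl-9-[(3E)-3-methyl-5-(phenylsulfonyl)pent-3-en-1-yl]pentadeca-2,5,13-trienoate | C[C@H](CC/C=C(\C)CO[Si](c1ccccc1)(c1ccccc1)C(C)(C)C)[C@](O)(CC/C(C)=C/C/C=C(/C)C(=O)OCC)CC/C(C)=C/CS(=O)(=O)c1ccccc1 | intermediate
29 | (2Z,5E,9S,10R,13E)-15-[(tert-butyldiphenylsilyl)oxy]-2,6,10,14-tetramethyl-9-[(3E)-3-methyl-5-(phenylsulfonyl)pent-3-en-1-yl]pentadeca-2,5,13-triene-1,9-diol | C[C@H](CC/C=C(\C)CO[Si](c1ccccc1)(c1ccccc1)C(C)(C)C)[C@](O)(CC/C(C)=C/C/C=C(/C)CO)CC/C(C)=C/CS(=O)(=O)c1ccccc1 | intermediate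
30 | (2Z,5E,9S,10R,13E)-1-bromo-15-[(tert-butyldiphenylsilyl)oxy]-2,6,10,14-tetramethyl-9-[(3E)-3-methyl-5-(phenylsulfonyl)pent-3-en-1-yl]pentadeca-2,5,13-trien-9-ol | C[C@H](CC/C=C(\C)CO[Si](c1ccccc1)(c1ccccc1)C(C)(C)C)[C@](O)(CC/C(C)=C/C/C=C(/C)CBr)CC/C(C)=C/CS(=O)(=O)c1ccccc1 | intermediate
31 | (1S,4E,7Z,11E)-1-{(2R,5E)-7-[(tert-butyldiphenylsilyl)oxy]-6-methylhept-5-en-2-yl}-4,8,12-trimethyl-10-(phenylsulfonyl)cyclotetradeca-4,7,11-trien-1-ol, both C10 epimers (C10 = C13 of the numbering above) | C/C1=C/C/C=C(\C)CC[C@@](O)([C@H](C)CC/C=C(\C)CO[Si](c2ccccc2)(c2ccccc2)C(C)(C)C)CC/C(C)=C/C(S(=O)(=O)c2ccccc2)C1 | intermediate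
32 | (1R,4E,7Z,11E)-1-{(2R,5E)-7-[(tert-butyldiphenylsilyl)oxy]-6-methylhept-5-en-2-yl}-4,8,12-trimethylcyclotetradeca-4,7,11-trien-1-ol | C/C1=C/C/C=C(\C)CC[C@@](O)([C@H](C)CC/C=C(\C)CO[Si](c2ccccc2)(c2ccccc2)C(C)(C)C)CC/C(C)=C/CC1 | intermediate
33 | (1R,4E,7Z,11E)-1-[(2R,5E)-7-hydroxy-6-methylhept-5-en-2-yl]-4,8,12-trimethylcyclotetradeca-4,7,11-trien-1-ol | C/C1=C/C/C=C(\C)CC[C@@](O)([C@H](C)CC/C=C(\C)CO)CC/C(C)=C/CC1 | target

Total step count: 23.
Longest linear sequence: 21 steps (steps 1–8, then 11–23; steps 9–10 make the side-chain bromide).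

Steps most likely to fail

Step 21 (ring closure). Intermolecular alkylation or base-induced 1,4-elimination of HBr across C3–C14 may outrun the slow fourteen-membered closure, and the sulfonyl allyl anion may lose its E geometry if the mixture has to be warmed. The fallback sets out from 26 and returns at 32. The ester of 26 would be reduced with iBu2AlH to the bis-allylic diol F1, both primary allylic hydroxyls converted with CBr4 and PPh3 into the bis(allylic bromide) F2, and F2 added slowly to Ni(CO)4 in N-methylpyrrolidone at 50 °C. This reductive allyl–allyl coupling through π-allylnickel bromide intermediates is a known way to close 12- to 18-membered 1,5-diene rings; it joins C13 and C14 without base and without a sulfone and gives 32 directly. Because π-allylnickel species can equilibrate, the alkene geometry on both sides of the new bond would have to be checked.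

Step 11 (epoxide opening). The opening may be slow or misdirected (Payne migration and attack elsewhere) because the nucleophile is a scarce, functionalised Grignard reagent that cannot be used in large excess. The fallback sets out from 12 and returns at 19. Commercial but-3-enylmagnesium bromide would be used in large excess with CuI to give the diol F3; selective tosylation gives the tosylate F4, and LiBHEt3 reduction, quenched without methanolysis so that the alkynylsilane is kept, gives the C1′-methyl compound F5. Cross-metathesis of the terminal alkene of F5 with methacrolein (second-generation Hoveyda–Grubbs catalyst, CH2Cl2, 40 °C; the trisubstituted alkenes and the silylated alkyne are poor metathesis partners) should give the (E)-enal F6. Luche reduction (NaBH4, CeCl3, MeOH) gives the allylic alcohol F7, and silylation with tBuPh2SiCl gives 19, which is carried on as in step 13.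

Step 5 (enol triflate geometry). Leakage through the chelated enolate, or isomerisation during the palladium coupling of step 6, would erode the alkene geometry and reappear later as loss of configurational purity at C8. The fallback sets out from 4 and returns at 10. Ohira–Bestmann homologation of 4 (dimethyl (1-diazo-2-oxopropyl)phosphonate, K2CO3, MeOH) gives the terminal alkyne F8, and nBuLi followed by ClCO2Et gives the ynoate F9. Bromide 8 is converted with Mg into the Grignard reagent F10, which is added to F9 in the presence of CuBr·SMe2 in THF at −78 °C with protonation at that temperature. The syn-carbocupration places arm a cis to the new hydrogen, that is trans to the ester, and gives 10.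

Further compounds
F1 | step 21 | (2Z,5E,9S,10R,13E)-15-[(tert-butyldiphenylsilyl)oxy]-9-[(3E)-5-hydroxy-3-methylpent-3-en-1-yl]-2,6,10,14-tetramethylpentadeca-2,5,13-triene-1,9-diol | C[C@H](CC/C=C(\C)CO[Si](c1ccccc1)(c1ccccc1)C(C)(C)C)[C@](O)(CC/C(C)=C/C/C=C(/C)CO)CC/C(C)=C/CO
F2 | step 21 | (2Z,5E,9S,10R,13E)-1-bromo-9-[(3E)-5-bromo-3-methylpent-3-en-1-yl]-15-[(tert-butyldiphenylsilyl)oxy]-2,6,10,14-tetramethylpentadeca-2,5,13-trien-9-ol | C[C@H](CC/C=C(\C)CO[Si](c1ccccc1)(c1ccccc1)C(C)(C)C)[C@](O)(CC/C(C)=C/C/C=C(/C)CBr)CC/C(C)=C/CBr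
F3 | step 11 | (2S,3R)-2-(but-3-en-1-yl)-3-{(3E)-5-[(tert-butyldimethylsilyl)oxy]-3-methylpent-3-en-1-yl}-7-(trimethylsilyl)hept-6-yne-1,3-diol | OC[C@H](CCC=C)[C@](O)(CCC#C[Si](C)(C)C)CC/C(C)=C/CO[Si](C)(C)C(C)(C)C
F4 | step 11 | primary 4-toluenesulfonate of F3, (2S,3R) | Cc1ccc(cc1)S(=O)(=O)OC[C@H](CCC=C)[C@](O)(CCC#C[Si](C)(C)C)CC/C(C)=C/CO[Si](C)(C)C(C)(C)C
F5 | step 11 | (5R,6R,9E)-11-[(tert-butyldimethylsilyl)oxy]-5,9-dimethyl-6-[4-(trimethylsilyl)but-3-yn-1-yl]undeca-1,9-dien-6-ol | C[C@H](CCC=C)[C@](O)(CCC#C[Si](C)(C)C)CC/C(C)=C/CO[Si](C)(C)C(C)(C)C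
F6 | step 11 | (2E,6R,7R,10E)-12-[(tert-butyldimethylsilyl)oxy]-7-hydroxy-2,6,10-trimethyl-7-[4-(trimethylsilyl)but-3-yn-1-yl]dodeca-2,10-dienal | C[C@H](CC/C=C(\C)C=O)[C@](O)(CCC#C[Si](C)(C)C)CC/C(C)=C/CO[Si](C)(C)C(C)(C)C
F7 | step 11 | (2E,6R,7R,10E)-12-[(tert-butyldimethylsilyl)oxy]-2,6,10-trimethyl-7-[4-(trimethylsilyl)but-3-yn-1-yl]dodeca-2,10-diene-1,7-diol | C[C@H](CC/C=C(\C)CO)[C@](O)(CCC#C[Si](C)(C)C)CC/C(C)=C/CO[Si](C)(C)C(C)(C)C
F8 | step 5 | tert-butyldimethyl{[(2E)-3-methylhept-2-en-6-yn-1-yl]oxy}silane | C#CCC/C(C)=C/CO[Si](C)(C)C(C)(C)C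
F9 | step 5 | ethyl (6E)-8-[(tert-butyldimethylsilyl)oxy]-6-methyloct-6-en-2-ynoate | CCOC(=O)C#CCC/C(C)=C/CO[Si](C)(C)C(C)(C)C
F10 | step 5 | [4-(trimethylsilyl)but-3-yn-1-yl]magnesium bromide | C[Si](C)(C)C#CCC[Mg]Br
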